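The noon run cannot have stopped for want of coupling partner: its flat stretch holds 56.3% target, which takes 51.2% of the partner charged. So I take substrate to be the limiting reagent, and what does not end as target as lost.

all flasks: free catalyst 0.1 mol%

| charge | substrate | coupling partner | remark |
|---|---|---|---|
| noon | 0.52 M | 1.1 equiv | run made earlier |
| spring | 0.81 M | 1.1 equiv | run made earlier |
| flask | 0.37 M | 1.10 equiv |  |

| run | time / h | target / % |
|---|---|---|
| noon | 0.417 | 21.0 |
| noon | 1.33 | 48.2 |
| noon | 2.50 | 54.4 |
| noon | 4.00 | 58.4 |
| noon | 5.00 | 55.2 |
| noon | 6.00 | 57.1 |
| spring | 0.417 | 35.3 |
| spring | 1.33 | 58.5 |
| spring | 2.50 | 60.1 |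
| spring | 4.00 | 59.6 |
| spring | 5.00 | 60.5 |
| spring | 6.00 | 59.9 |

(scatter of a reading: 1 percentage point)

- factor on the rate of making target when 50% of the substrate are converted if coupling partner is charged twice over
- factor on the rate when 50% of the substrate are converted if free catalyst is charged at 0.02 mol% instead

The spring run stands flat at 60.0%, so the two runs lose 43.7% and 40.0%. I would like one loss for both runs and this flask, but spring sits 3.7 percentage points above noon against a scatter of 1 point per reading, so I keep the drift. Carried along the logarithm of the substrate concentration down to 0.37 M, it gives this flask 46.6%. This loss share, the part of the substrate charged that does not end as target, is what I watch in the flat stretch of the repeat.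

Now I follow one substrate molecule. Free catalyst takes it off, and at a fork it then reaches target or is lost. Suppose the target branch needs free catalyst a second time and the lost branch does not. Less catalyst then slows the leaving in proportion and also worsens the fork, so the order in free catalyst is one plus the loss share, and the ratio is 0.0945, which is an order of 1.47. My objection is that the share itself may grow as catalyst falls, so I expect the factor at or below this. If I charge the whole drift to coupling partner, doubling it trims the loss and gives 1.11. But substrate and catalyst rose with partner between the runs, so this stays a guess.

The forecast gives 1.9 and 0.3, each above mine, and says: “These runs cannot separate the two”.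

The flask gives 1.24 and 0.0838.

    substrate + free catalyst → free catalyst + open intermediate (k = 61.0 M⁻¹ min⁻¹)
    free catalyst + open intermediate ⇌ catalyst intermediate (K = 2.30 M⁻¹, k = 320 M⁻¹ min⁻¹)
    substrate + open intermediate → side product (k = 0.180 M⁻¹ min⁻¹)
    coupling partner + catalyst intermediate → free catalyst + target (k = 300 M⁻¹ min⁻¹)

After 8.00 h this flask holds 53.8% target and 46.2% side product, against the 46.6% I carried, and its ratio means an order of 1.54 over that change of loading, against my 1.47. The reaction of substrate with open intermediate costs this flask a part of its rate: without this reaction, the rate at 50% conversion stands at 1.51 times the actual one. Without this reaction the loss share is zero, so the rule gives one, and the apparent order in free catalyst at that conversion is 1.0 instead of 1.3.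

The numbers in the tables were generated by integration for an exercise; the scatter is artificial.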